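The chromone is cut at C4a–C5. Ring A (C4a, C5, C6, C7, C8, C8a) carries oxygen on C5, C7 and C8a, the 1,3,5-pattern of a folded poly-β-carbonyl chain, and the pyranone ring (O1, C2, C3, C4) is a dehydrated 1,3,5-triketone that can be carried intact from a simple commercial pyranone. The key step exploits both features: a 4-pyranone bearing the protected (S)-hydroxy-ester chain on C2 and a methyl 3-oxobutanoate arm on C8a is folded by Mg(OMe)2, so that ring carbon C4a is acylated by the terminal ester and ring A appears as the 5,7-diol in one operation. Methylation and acid deprotection finish the synthesis.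

Key step: step 9

Remark: atom labels O1 to C8a follow chromone numbering and are also used for the pyranone intermediates; (S)-BINAP is assumed to give the 3S alcohol in step 3, in the same sense as with simple 3-oxoalkanoates (C2 outranks C4 in both cases).

Step 1
Reactants: 1 Meldrum's acid (2,2-dimethyl-1,3-dioxane-4,6-dione); 2 4-chlorobutanoyl chloride
Product: 3 5-(4-chloro-1-hydroxybutylidene)-2,2-dimethyl-1,3-dioxane-4,6-dione
Conditions: pyridine (2.2 equiv), CH2Cl2, 0 °C to rt; wash with 1 M HCl, concentrate, use crude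
Reagents that add atoms: none
Why: C-Acylation of Meldrum's acid: its pyridinium enolate attacks the acid chloride to give the enolised acyl Meldrum's acid, while the primary alkyl chloride is inert at 0 °C.

Step 2
Reactants: 3 5-(4-chloro-1-hydroxybutylidene)-2,2-dimethyl-1,3-dioxane-4,6-dione
Product: 4 tert-butyl 6-chloro-3-oxohexanoate
Conditions: t-BuOH (5 equiv), toluene, 90 °C
Reagents that add atoms: tert-butanol, CC(C)(C)O
Why: Alcoholysis of an acyl Meldrum's acid: heating expels acetone to give an acylketene that tert-butanol traps, and the malonic half acid loses CO2 to leave the tert-butyl β-keto ester under neutral conditions that do not cyclise the chloride.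

Step 3
Reactants: 4 tert-butyl 6-chloro-3-oxohexanoate
Product: 5 tert-butyl (S)-6-chloro-3-hydroxyhexanoate
Conditions: H2 (10 atm), RuCl2[(S)-BINAP] (0.5 mol %), MeOH, 50 °C
Reagents that add atoms: none
Why: Noyori asymmetric hydrogenation of a β-keto ester: the substrate chelates ruthenium through its ketone and ester oxygens and the (S)-BINAP ligand directs hydride to the face that gives the 3S alcohol, with the primary chloride and the tert-butyl ester untouched.

Step 4
Reactants: 5 tert-butyl (S)-6-chloro-3-hydroxyhexanoate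
Product: 6 tert-butyl (S)-3-(tert-butyldimethylsilyloxy)-6-chlorohexanoate
Conditions: TBSCl, imidazole, DMF, rt
Reagents that add atoms: tert-butyldimethylsilyl chloride (TBSCl), CC(C)(C)[Si](C)(C)Cl
Why: Imidazole-promoted silylation of a secondary alcohol; the weak base does not trigger displacement of the chloride by the hydroxyl (tetrahydrofuran formation), and the silyl ether blocks that cyclisation in the later basic steps.

Step 5
Reactants: 6 tert-butyl (S)-3-(tert-butyldimethylsilyloxy)-6-chlorohexanoate
Product: 7 tert-butyl (S)-3-(tert-butyldimethylsilyloxy)-6-iodohexanoate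
Conditions: NaI (5 equiv), NaHCO3 (0.1 equiv), 2-butanone, 80 °C
Reagents that add atoms: sodium iodide, [Na+].[I-]
Why: Finkelstein halide exchange (SN2 at the primary carbon, driven by precipitation of NaCl) should give the more reactive iodide without touching the remote stereocentre.

Step 6
Reactants: 8 2,6-dimethyl-4H-pyran-4-one; 7 tert-butyl (S)-3-(tert-butyldimethylsilyloxy)-6-iodohexanoate
Product: 10 tert-butyl (S)-3-(tert-butyldimethylsilyloxy)-7-(6-methyl-4-oxo-4H-pyran-2-yl)heptanoate, via lithium dienolate of the dimethylpyranone 9 (not isolated)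
Conditions: 8 (3.0 equiv), LiN(SiMe3)2 (2.8 equiv), THF, −78 °C; then 7 (1.0 equiv), −78 to 0 °C
Reagents that add atoms: none
Why: Lateral (vinylogous) alkylation: the 2-methyl group of a 4-pyranone is deprotonated to a lithium dienolate that is alkylated at its exocyclic carbon by the primary iodide in an SN2 reaction; the excess of cheap pyranone suppresses double alkylation and the delocalised anion is too weak a base to enolise the tert-butyl ester, so the silyloxy stereocentre is not endangered.

Step 7
Reactants: 10 tert-butyl (S)-3-(tert-butyldimethylsilyloxy)-7-(6-methyl-4-oxo-4H-pyran-2-yl)heptanoate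
Product: 12 2-{6-[(S)-7-tert-butoxy-5-(tert-butyldimethylsilyloxy)-7-oxoheptyl]-4-oxo-4H-pyran-2-yl}acetic acid, via lithium dienolate of the alkylpyranone 11 (not isolated)
Conditions: LiN(SiMe3)2 (1.2 equiv), THF, −78 °C; dry CO2, −78 to −20 °C; cold aqueous HCl to pH 3, use crude
Reagents that add atoms: carbon dioxide, O=C=O
Why: Lateral carboxylation: kinetic deprotonation takes the unhindered methyl group in preference to the chain methylene, and the dienolate adds to CO2 at its exocyclic carbon to give the pyranonylacetic acid, which is kept cold and used directly because such vinylogous β-keto acids can lose CO2 on heating.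

Step 8
Reactants: 12 2-{6-[(S)-7-tert-butoxy-5-(tert-butyldimethylsilyloxy)-7-oxoheptyl]-4-oxo-4H-pyran-2-yl}acetic acid; 13 potassium methyl malonate (potassium 3-methoxy-3-oxopropanoate)
Product: 16 methyl 4-{6-[(S)-7-tert-butoxy-5-(tert-butyldimethylsilyloxy)-7-oxoheptyl]-4-oxo-4H-pyran-2-yl}-3-oxobutanoate, via acyl imidazolide 14 (not isolated), via acylmalonate half ester 15 (not isolated)
Conditions: 1,1'-carbonyldiimidazole (CDI, 1.1 equiv), THF, 0 °C to rt; then 13 (2 equiv), MgCl2 (2 equiv), THF, rt; cold aqueous HCl work-up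
Reagents that add atoms: none
Why: Masamune-type chain extension: the acyl imidazolide acylates the magnesium chelate of the malonate half ester at carbon under nearly neutral conditions and the acylmalonate loses CO2 on acidification, giving the β-keto ester arm without exposing the silyl ether, the tert-butyl ester or the pyranone to strong base.

Step 9
Reactants: 16 methyl 4-{6-[(S)-7-tert-butoxy-5-(tert-butyldimethylsilyloxy)-7-oxoheptyl]-4-oxo-4H-pyran-2-yl}-3-oxobutanoate
Product: 17 tert-butyl (S)-3-(tert-butyldimethylsilyloxy)-7-(5,7-dihydroxy-4-oxo-4H-chromen-2-yl)heptanoate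
Conditions: Mg(OMe)2 (6 equiv), MeOH, 0.02 M, rt to 60 °C; cold aqueous HCl to pH 3
Reagents that add atoms: none
Why: Proposed new method: Mg(OMe)2 removes a proton from the C8 methylene, which is acidified by both the C7 ketone and the pyranone, to give a magnesium dienolate (O4–C4=C4a–C8a=C8) whose alpha carbon C4a is nucleophilic; C4a adds to the carbonyl of the methyl ester (C5), methoxide leaves, and the resulting ring A triketone tautomer loses the C4a proton and enolises to the aromatic 5,7-diol, held as a magnesium chelate between O5 and O4 until acid work-up. The closest known reaction type is the Claisen-mode cyclisation of 3,5,7-triketo esters and of pyrone-masked polyketides to acylphloroglucinols under Mg(OMe)2, and what is new is that the nucleophile is a ring carbon of an intact 4-pyranone; should methoxide open the pyranone reversibly, C4a becomes a triketone methylene, the same C4a–C5 bond forms and the acid work-up closes O1–C2 again. Ring A closes in a 6-exo-trig mode, the ester C=O lying outside the forming ring C4a–C8a–C8–C7–C6–C5. No stereocentre is created, and the existing silyloxy stereocentre cannot be epimerised by methoxide. The step needs C-acylation at C4a to win over aldol folding and over intermolecular condensation: with the C2, C4 and C8a carbonyls locked in the pyranone, attack of C6 on C4 would require a bridgehead alkene, C3 has no electrophile within reach, the tert-butyl ester is hindered and inert to methoxide, magnesium bridging O4 and the ester carbonyl templates the closure, and high dilution disfavours dimerisation.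

Step 10
Reactants: 17 tert-butyl (S)-3-(tert-butyldimethylsilyloxy)-7-(5,7-dihydroxy-4-oxo-4H-chromen-2-yl)heptanoate
Product: 18 tert-butyl (S)-3-(tert-butyldimethylsilyloxy)-7-(5,7-dimethoxy-4-oxo-4H-chromen-2-yl)heptanoate
Conditions: Me2SO4 (4 equiv), K2CO3 (5 equiv), acetone, reflux
Reagents that add atoms: dimethyl sulfate, COS(=O)(=O)OC
Why: Williamson O-methylation of both phenols; excess reagent and reflux are used because the 5-OH is hydrogen-bonded to the C4 carbonyl, and carbonate in acetone leaves the silyl ether and the tert-butyl ester intact.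

Step 11
Reactants: 18 tert-butyl (S)-3-(tert-butyldimethylsilyloxy)-7-(5,7-dimethoxy-4-oxo-4H-chromen-2-yl)heptanoate
Product: 19 Penithochromone P, (S)-7-(5,7-dimethoxy-4-oxo-4H-chromen-2-yl)-3-hydroxyheptanoic acid
Conditions: CF3CO2H/H2O 9:1, 0 °C to rt; concentrate, aqueous work-up
Reagents that add atoms: none
Why: Acidolysis: aqueous trifluoroacetic acid cleaves the tert-butyl ester by loss of the tert-butyl cation as isobutene and hydrolyses the secondary silyl ether at silicon, so the C–O bond of the stereocentre is never broken and the 3S configuration is retained, while the chromone and the aryl methyl ethers are stable to acid.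

Compound list
1 | Meldrum's acid (2,2-dimethyl-1,3-dioxane-4,6-dione) | CC1(C)OC(=O)CC(=O)O1 | starting material
2 | 4-chlorobutanoyl chloride | O=C(Cl)CCCCl | starting material
3 | 5-(4-chloro-1-hydroxybutylidene)-2,2-dimethyl-1,3-dioxane-4,6-dione | CC1(C)OC(=O)C(=C(O)CCCCl)C(=O)O1 | intermediate
4 | tert-butyl 6-chloro-3-oxohexanoate | CC(C)(C)OC(=O)CC(=O)CCCCl | intermediate
5 | tert-butyl (S)-6-chloro-3-hydroxyhexanoate | ClCCC[C@H](O)CC(=O)OC(C)(C)C | intermediate
6 | tert-butyl (S)-3-(tert-butyldimethylsilyloxy)-6-chlorohexanoate | ClCCC[C@H](O[Si](C)(C)C(C)(C)C)CC(=O)OC(C)(C)C | intermediate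
7 | tert-butyl (S)-3-(tert-butyldimethylsilyloxy)-6-iodohexanoate | ICCC[C@H](O[Si](C)(C)C(C)(C)C)CC(=O)OC(C)(C)C | intermediate
8 | 2,6-dimethyl-4H-pyran-4-one | Cc1cc(=O)cc(C)o1 | starting material
9 | lithium 2-methyl-6-methylidene-6H-pyran-4-olate (lateral lithium dienolate of 8) | [Li+].[O-]C1=CC(=C)OC(C)=C1 | intermediate
10 | tert-butyl (S)-3-(tert-butyldimethylsilyloxy)-7-(6-methyl-4-oxo-4H-pyran-2-yl)heptanoate | Cc1cc(=O)cc(CCCC[C@H](O[Si](C)(C)C(C)(C)C)CC(=O)OC(C)(C)C)o1 | intermediate
11 | lithium 2-[(S)-7-tert-butoxy-5-(tert-butyldimethylsilyloxy)-7-oxoheptyl]-6-methylidene-6H-pyran-4-olate (lateral lithium dienolate of 10) | [Li+].[O-]C1=CC(=C)OC(CCCC[C@H](O[Si](C)(C)C(C)(C)C)CC(=O)OC(C)(C)C)=C1 | intermediate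
12 | 2-{6-[(S)-7-tert-butoxy-5-(tert-butyldimethylsilyloxy)-7-oxoheptyl]-4-oxo-4H-pyran-2-yl}acetic acid | OC(=O)Cc1cc(=O)cc(CCCC[C@H](O[Si](C)(C)C(C)(C)C)CC(=O)OC(C)(C)C)o1 | intermediate
13 | potassium methyl malonate (potassium 3-methoxy-3-oxopropanoate) | COC(=O)CC(=O)[O-].[K+] | starting material
14 | tert-butyl (S)-3-(tert-butyldimethylsilyloxy)-7-{6-[2-(1H-imidazol-1-yl)-2-oxoethyl]-4-oxo-4H-pyran-2-yl}heptanoate (acyl imidazolide) | O=C(Cc1cc(=O)cc(CCCC[C@H](O[Si](C)(C)C(C)(C)C)CC(=O)OC(C)(C)C)o1)n1ccnc1 | intermediate
15 | 4-{6-[(S)-7-tert-butoxy-5-(tert-butyldimethylsilyloxy)-7-oxoheptyl]-4-oxo-4H-pyran-2-yl}-2-(methoxycarbonyl)-3-oxobutanoic acid (magnesium-bound acylmalonate, drawn as the free acid; the malonate carbon is configurationally undefined and is lost as a stereocentre on decarboxylation) | COC(=O)C(C(=O)O)C(=O)Cc1cc(=O)cc(CCCC[C@H](O[Si](C)(C)C(C)(C)C)CC(=O)OC(C)(C)C)o1 | intermediate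
16 | methyl 4-{6-[(S)-7-tert-butoxy-5-(tert-butyldimethylsilyloxy)-7-oxoheptyl]-4-oxo-4H-pyran-2-yl}-3-oxobutanoate | COC(=O)CC(=O)Cc1cc(=O)cc(CCCC[C@H](O[Si](C)(C)C(C)(C)C)CC(=O)OC(C)(C)C)o1 | intermediate
17 | tert-butyl (S)-3-(tert-butyldimethylsilyloxy)-7-(5,7-dihydroxy-4-oxo-4H-chromen-2-yl)heptanoate | Oc1cc(O)c2c(=O)cc(CCCC[C@H](O[Si](C)(C)C(C)(C)C)CC(=O)OC(C)(C)C)oc2c1 | intermediate
18 | tert-butyl (S)-3-(tert-butyldimethylsilyloxy)-7-(5,7-dimethoxy-4-oxo-4H-chromen-2-yl)heptanoate | COc1cc(OC)c2c(=O)cc(CCCC[C@H](O[Si](C)(C)C(C)(C)C)CC(=O)OC(C)(C)C)oc2c1 | intermediate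
19 | Penithochromone P, (S)-7-(5,7-dimethoxy-4-oxo-4H-chromen-2-yl)-3-hydroxyheptanoic acid | COc1cc(OC)c2c(=O)cc(CCCC[C@H](O)CC(=O)O)oc2c1 | target

Total step count: 11. Longest linear sequence: 11 steps (1 and 2 to 19; 8 and 13 enter as commercial materials).

Steps most likely to fail

Step 9 (the proposed new method). The dienolate may fail to engage the ester because the magnesium chelate of the β-keto ester rests as an unreactive enolate. Methoxide may instead cleave the keto ester arm by retro-Claisen attack at C7, or the pyranone may open and fold by aldol condensation. The fallback uses known chemistry and builds the chromone first, then attaches the chain. It sets out from iodide 7. Commercial 2'-hydroxy-4',6'-dimethoxyacetophenone is condensed with ethyl acetate (NaH, THF) to 1-(2-hydroxy-4,6-dimethoxyphenyl)butane-1,3-dione F1, which is cyclodehydrated (HCl, acetic acid) to 5,7-dimethoxy-2-methyl-4H-chromen-4-one F2. Lateral deprotonation with LiN(iPr)2 in THF at −78 °C gives lithium 5,7-dimethoxy-2-methylidene-2H-chromen-4-olate F3, which is alkylated with 7. This returns to the route at compound 18, so that only step 11 remains.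

Step 6. The SN2 reaction of the delocalised dienolate with an unactivated iodide may be sluggish, with competing O-alkylation, double alkylation or base-induced elimination of the silyloxy group. The fallback replaces the alkylation by a carbonyl addition and sets out from iodide 7. Kornblum-type oxidation with trimethylamine N-oxide in DMSO gives tert-butyl (S)-3-(tert-butyldimethylsilyloxy)-6-oxohexanoate F4. Aldol addition of lithium dienolate 9 at −78 °C gives tert-butyl (3S)-3-(tert-butyldimethylsilyloxy)-6-hydroxy-7-(6-methyl-4-oxo-4H-pyran-2-yl)heptanoate F5 as a mixture of carbinol epimers, which is of no consequence. Mesylation (MsCl, Et3N) gives tert-butyl (3S)-3-(tert-butyldimethylsilyloxy)-6-(methylsulfonyloxy)-7-(6-methyl-4-oxo-4H-pyran-2-yl)heptanoate F6, and DBU eliminates it in the same flask to tert-butyl (S,E)-3-(tert-butyldimethylsilyloxy)-7-(6-methyl-4-oxo-4H-pyran-2-yl)hept-6-enoate F7. Hydrogenation of the exocyclic alkene (H2, 1 atm, palladium on carbon, ethyl acetate, monitored so that the pyranone ring is not reduced) returns to the route at compound 10.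

Step 8. Acid 12 may lose CO2, or its acidic acyl imidazolide may self-condense, before the malonate attacks. The fallback builds the arm by forming C7–C8 and then C5–C6 and sets out from compound 10. Its lithium dienolate 11 is acetylated with N-methoxy-N-methylacetamide to tert-butyl (S)-3-(tert-butyldimethylsilyloxy)-7-[4-oxo-6-(2-oxopropyl)-4H-pyran-2-yl]heptanoate F8. LiN(iPr)2 (2.2 equiv, THF, −78 °C) converts this into the dilithium dienediolate F9, whose terminal carbon, the most nucleophilic site of a 1,3-dicarbonyl-type dianion, is carboxylated with dimethyl carbonate. This returns to the route at compound 16.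

Further compounds
F1 | step 9 | 1-(2-hydroxy-4,6-dimethoxyphenyl)butane-1,3-dione | CC(=O)CC(=O)c1c(O)cc(OC)cc1OC
F2 | step 9 | 5,7-dimethoxy-2-methyl-4H-chromen-4-one | COc1cc(OC)c2c(=O)cc(C)oc2c1
F3 | step 9 | lithium 5,7-dimethoxy-2-methylidene-2H-chromen-4-olate | [Li+].[O-]C1=CC(=C)Oc2cc(OC)cc(OC)c12
F4 | step 6 | tert-butyl (S)-3-(tert-butyldimethylsilyloxy)-6-oxohexanoate | O=CCC[C@H](O[Si](C)(C)C(C)(C)C)CC(=O)OC(C)(C)C
F5 | step 6 | tert-butyl (3S)-3-(tert-butyldimethylsilyloxy)-6-hydroxy-7-(6-methyl-4-oxo-4H-pyran-2-yl)heptanoate (both C6 epimers) | Cc1cc(=O)cc(CC(O)CC[C@H](O[Si](C)(C)C(C)(C)C)CC(=O)OC(C)(C)C)o1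
F6 | step 6 | tert-butyl (3S)-3-(tert-butyldimethylsilyloxy)-6-(methylsulfonyloxy)-7-(6-methyl-4-oxo-4H-pyran-2-yl)heptanoate (both C6 epimers) | Cc1cc(=O)cc(CC(OS(C)(=O)=O)CC[C@H](O[Si](C)(C)C(C)(C)C)CC(=O)OC(C)(C)C)o1
F7 | step 6 | tert-butyl (S,E)-3-(tert-butyldimethylsilyloxy)-7-(6-methyl-4-oxo-4H-pyran-2-yl)hept-6-enoate | Cc1cc(=O)cc(/C=C/CC[C@H](O[Si](C)(C)C(C)(C)C)CC(=O)OC(C)(C)C)o1
F8 | step 8 | tert-butyl (S)-3-(tert-butyldimethylsilyloxy)-7-[4-oxo-6-(2-oxopropyl)-4H-pyran-2-yl]heptanoate | CC(=O)Cc1cc(=O)cc(CCCC[C@H](O[Si](C)(C)C(C)(C)C)CC(=O)OC(C)(C)C)o1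
F9 | step 8 | dilithium dienediolate of F8 (deprotonated at the ring-side methylene and the terminal methyl) | [Li+].[Li+].C=C([O-])C=C1C=C([O-])C=C(CCCC[C@H](O[Si](C)(C)C(C)(C)C)CC(=O)OC(C)(C)C)O1
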